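**Retrosynthetic overview**

1. Ring D is formed last: C16–CH3 by exo-selective MeMgBr addition to a C15/C16 dione, and C15–C16 by pinacol coupling of a dialdehyde on C8 and C13.
2. The δ-lactone (C20–O–C7), the C10–C20 bond and the C3–O ether bond come from one enolate hydroxymethylation / seven-to-six acyl shift / oxa-Michael cascade on a seven-membered lactone in which C7 is held temporarily on O6.
3. Key disconnection: the C9–C10 bond together with a one-carbon contraction of ring C (C8, C9, C11, C12, C13, C14) to the cyclopentene C8, C9, C12, C13, C14. Forward, C11 enters as CBr2 and silver-triggered electrocyclic opening gives the 2-bromoallyl cation C9–C11–C12, which C10 of the ring A silyl dienol ether captures at C9 through the C7 ester tether.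
4. Enabling feature: ring C is an all-carbon, unfunctionalized ring whose C9 is bonded both to C10 (α-carbon of the C1 ketone, hence an enol nucleophile) and to the quaternary C8, whose carboxyl C7 serves as the tether. C11 and C12 are plain CH2 groups, so the vinyl bromide left by the ring expansion is erased by hydrogenolysis.
5. Ring order: ring A (from 4,4-dimethylcyclohexadienone) and the cyclopentene (from norbornadiene) → ring C plus temporary oxepanone (step 14) → δ-lactone and tetrahydrofuran (step 15) → ring D (steps 19–21).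

Key step: step 14

Remark: atom numbers follow the ent-kaurane skeleton of the target (C1 ketone, C3–O–C6 ether, C4 CMe2, C7 lactone C=O, C8 quaternary, C10 spiro carbon, C15 ketone, C16 carbinol, C20 lactone CH2); TBDPS = tert-butyldiphenylsilyl, TBS = tert-butyldimethylsilyl.

Step 1
Reactants: 1 4,4-dimethylcyclohexa-2,5-dien-1-one
Product: 2 (S)-4,4-dimethyl-5-vinylcyclohex-2-en-1-one
Conditions: potassium vinyltrifluoroborate (1.2 equiv), [Rh(cod)2]BF4 (3 mol %, cod = cycloocta-1,5-diene), (S)-BINAP (3.3 mol %), toluene/H2O 4:1, 100 °C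
Reagents that add atoms: potassium vinyltrifluoroborate, [K+].C=C[B-](F)(F)F
Why: Rhodium-catalysed asymmetric conjugate addition of an alkenyltrifluoroborate (Hayashi–Miyaura type) should desymmetrize the achiral dienone, the (S)-BINAP complex choosing one enantiotopic face of a β-carbon so that C5 is formed with S configuration (sense assigned by analogy with cyclohex-2-enone).

Step 2
Reactants: 2 (S)-4,4-dimethyl-5-vinylcyclohex-2-en-1-one
Product: 4 (R)-5-(hydroxymethyl)-4,4-dimethylcyclohex-2-en-1-one, via aldehyde 3 (not isolated)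
Conditions: OsO4 (2 mol %), NaIO4 (2.2 equiv), 2,6-lutidine, dioxane/H2O 3:1, rt; extractive work-up, then NaBH4 (0.5 equiv), MeOH/CH2Cl2, −78 °C
Reagents that add atoms: osmium tetroxide, O=[Os](=O)(=O)=O (catalytic oxygen carrier); sodium periodate, [Na+].[O-]I(=O)(=O)=O; water, O
Why: Lemieux–Johnson cleavage should take the electron-rich vinyl group in preference to the electron-poor enone double bond, and the epimerizable aldehyde is reduced at once at −78 °C, where NaBH4 reduces aldehydes much faster than enones, so C5 is untouched (its descriptor changes to R only through the priority rules).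

Step 3
Reactants: 5 norbornadiene
Product: 6 cis-cyclopent-4-ene-1,3-dicarboxylic acid
Conditions: RuCl3·xH2O (2 mol %), NaIO4 (4.1 equiv, slow addition), EtOAc/MeCN/H2O 2:2:3, 0 °C
Reagents that add atoms: sodium periodate, [Na+].[O-]I(=O)(=O)=O; water, O
Why: Ruthenium tetroxide-catalysed oxidative cleavage (Sharpless conditions) of one strained norbornadiene double bond should give the diacid with the cis geometry inherited from the bicycle, the less strained cyclopentene double bond surviving while periodate is limiting.

Step 4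
Reactants: 6 cis-cyclopent-4-ene-1,3-dicarboxylic acid
Product: 7 3-oxabicyclo[3.2.1]oct-6-ene-2,4-dione (meso anhydride)
Conditions: Ac2O, 100 °C
Reagents that add atoms: none
Why: Dehydration of a cis-1,3-diacid to the bridged glutaric-type anhydride with acetic anhydride is a standard cyclization.

Step 5
Reactants: 7 3-oxabicyclo[3.2.1]oct-6-ene-2,4-dione
Product: 8 (1S,3R)-3-(methoxycarbonyl)cyclopent-4-ene-1-carboxylic acid
Conditions: MeOH (10 equiv), quinidine (1.1 equiv), toluene, −55 °C
Reagents that add atoms: methanol, CO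
Why: Cinchona alkaloid-mediated desymmetrizing methanolysis of a meso anhydride should fix both ring stereocentres (future C8 and C13) at once, quinidine being chosen to direct methanol to the carbonyl that becomes the C8 ester (quinine would give the antipode).

Step 6
Reactants: 8 (1S,3R)-3-(methoxycarbonyl)cyclopent-4-ene-1-carboxylic acid
Product: 10 methyl (1R,4S)-4-(hydroxymethyl)cyclopent-2-ene-1-carboxylate, via mixed carbonic anhydride 9 (not isolated)
Conditions: i-BuOCOCl, N-methylmorpholine, THF, −15 °C; then NaBH4, THF/H2O, 0 °C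
Reagents that add atoms: none
Why: Reduction of the acid through its mixed carbonic anhydride with NaBH4 is chemoselective beside the ester and the alkene and touches no stereocentre.

Step 7
Reactants: 10 methyl (1R,4S)-4-(hydroxymethyl)cyclopent-2-ene-1-carboxylate
Product: 11 methyl (1R,4S)-4-[(tert-butyldiphenylsilyloxy)methyl]cyclopent-2-ene-1-carboxylate
Conditions: TBDPSCl, imidazole, DMF, rt
Reagents that add atoms: tert-butyl(chloro)diphenylsilane, CC(C)(C)[Si](Cl)(c1ccccc1)c1ccccc1
Why: Standard silylation of a primary alcohol, the bulky TBDPS group being chosen because its oxygen is a poor nucleophile in step 14.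

Step 8
Reactants: 11 methyl (1R,4S)-4-[(tert-butyldiphenylsilyloxy)methyl]cyclopent-2-ene-1-carboxylate
Product: 12 (1R,4S)-1-(methoxycarbonyl)-4-[(tert-butyldiphenylsilyloxy)methyl]cyclopent-2-ene-1-carboxylic acid
Conditions: LiN(i-Pr)2 (1.1 equiv), THF, −78 °C; then CO2 (gas), −78 °C; cold acidic work-up
Reagents that add atoms: carbon dioxide, O=C=O
Why: α-Carboxylation of the ester dienolate should create the quaternary C8, CO2 entering the flat dienolate anti to the silyloxymethyl group so that the new carboxyl (future C7) is trans and the ester (future C15) cis to that group.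

Step 9
Reactants: 12 (1R,4S)-1-(methoxycarbonyl)-4-[(tert-butyldiphenylsilyloxy)methyl]cyclopent-2-ene-1-carboxylic acid
Product: 13 (1S,4S)-1-(hydroxymethyl)-4-[(tert-butyldiphenylsilyloxy)methyl]cyclopent-2-ene-1-carboxylic acid
Conditions: LiBH4 (2.5 equiv), THF, 0 °C → rt
Reagents that add atoms: none
Why: LiBH4 reduces the methyl ester while the lithium carboxylate is inert, a known way to tell apart the two carbonyl groups of a malonic half-ester.

Step 10
Reactants: 13 (1S,4S)-1-(hydroxymethyl)-4-[(tert-butyldiphenylsilyloxy)methyl]cyclopent-2-ene-1-carboxylic acid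
Product: 15 (1S,4S)-1,4-bis[(tert-butyldiphenylsilyloxy)methyl]cyclopent-2-ene-1-carboxylic acid, via silyl ester 14 (not isolated)
Conditions: TBDPSCl (2.5 equiv), imidazole, DMF, rt; then K2CO3, MeOH/H2O, rt
Reagents that add atoms: tert-butyl(chloro)diphenylsilane, CC(C)(C)[Si](Cl)(c1ccccc1)c1ccccc1
Why: Silylation of alcohol and acid followed by mild carbonate hydrolysis of the labile silyl ester leaves the neopentyl silyl ether in place.

Step 11
Reactants: 15 (1S,4S)-1,4-bis[(tert-butyldiphenylsilyloxy)methyl]cyclopent-2-ene-1-carboxylic acid; 4 (R)-5-(hydroxymethyl)-4,4-dimethylcyclohex-2-en-1-one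
Product: 16 [(1R)-2,2-dimethyl-5-oxocyclohex-3-en-1-yl]methyl (1S,4S)-1,4-bis[(tert-butyldiphenylsilyloxy)methyl]cyclopent-2-ene-1-carboxylate
Conditions: 2-methyl-6-nitrobenzoic anhydride (1.3 equiv), DMAP (0.2 equiv), Et3N, CH2Cl2, rt
Reagents that add atoms: none
Why: Shiina esterification suits an α-quaternary acid and a β-branched primary alcohol and places the C7 acyl group on O6 as the temporary tether.

Step 12
Reactants: 16 ester of acid 15 with alcohol 4
Product: 17 6,6-dibromobicyclo[3.1.0]hexane ester (CBr2 added across C9=C12, drawn anti to the two silyloxymethyl groups)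
Conditions: PhHgCBr3 (2 equiv), benzene, 80 °C
Reagents that add atoms: phenyl(tribromomethyl)mercury, BrC(Br)(Br)[Hg]c1ccccc1
Why: Seyferth dibromocarbene transfer under neutral conditions should cyclopropanate the cis-disubstituted cyclopentene while the electron-poor enone is inert, and the facial ratio does not matter because both diastereomers give the same cation in step 14.

Step 13
Reactants: 17 6,6-dibromobicyclo[3.1.0]hexane ester
Product: 18 silyl dienol ether of 17 (ring A as 2-(tert-butyldimethylsilyloxy)cyclohexa-1,3-diene, C1(OTBS)=C10)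
Conditions: TBSOTf (1.3 equiv), Et3N (2 equiv), CH2Cl2, −78 → 0 °C
Reagents that add atoms: tert-butyldimethylsilyl triflate, CC(C)(C)[Si](C)(C)OS(=O)(=O)C(F)(F)F
Why: Soft enolization of the enone at its only α′-position (C10) gives the cross-conjugated silyloxydiene, the ester having no α-hydrogen.

Step 14
Reactants: 18 silyl dienol ether
Product: 20 seven-membered lactone (ring A enone with H at C10; C10–C9 bond to ring C carrying C11(Br)=C12; C6–O–C7(=O)–C8 closed as oxepanone), via allyl cation 19 (not isolated)
Conditions: AgOTf (1.5 equiv), 2,6-di-tert-butyl-4-methylpyridine (1.5 equiv), CH2Cl2, −40 °C → rt, dark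
Reagents that add atoms: none
Why: Proposed new method: AgOTf removes the bromide that lies syn to the five-membered ring and the C9–C12 bond opens in the same disrotatory two-electron electrocyclic event, so that the cyclopentane C8–C9–C12–C13–C14 becomes the six-membered ring C as the 2-bromocyclohexenyl (allyl) cation C9–C11(Br)–C12 (19), which is then attacked at C9 by C10 of the tethered silyloxydiene with loss of the silyl group as TBSOTf. The closest known reaction type is the silver-promoted electrocyclic ring opening of 6,6-dibromobicyclo[3.1.0]hexanes with capture of the allyl cation by tethered nitrogen, oxygen or arene nucleophiles, joined here to the SN1 (Mukaiyama-type) alkylation of a silyl enol ether by an allyl cation; a silyl dienol ether as the internal carbon nucleophile is the untested part. Ring C is closed by ring expansion (opening of the cyclopropane bond shared with the five-membered ring) and the temporary oxepanone C5–C6–O–C7–C8–C9–C10 by 7-exo attack of the enol ether carbon (enol double bond exocyclic to the new ring) on the cation terminus. The new stereocentre C9 is controlled by the tether: C10 can reach C9 only on the face of C8 that carries the ester carbonyl C7, which places C10 cis to C7 as the target requires, whereas the C10–H centre formed at the same time need not be controlled because it is enolized in step 15. The step needs site selectivity between the two cation termini and carbon- over oxygen-capture; the first is secured by ring size (seven-membered closure at C9 against nine-membered closure at C12), the second by the much higher nucleophilicity of the silyl dienol ether than of the hindered TBDPS ether oxygens and by the hindered pyridine base, which protects the dienol ether from protodesilylation. Both cyclopropane diastereomers of 18 should converge on the same cation, since in each the bromide syn to the ring is the one that leaves.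

Step 15
Reactants: 20 seven-membered lactone
Product: 23 C3–O–C6 ether δ-lactone vinyl bromide (ring A, tetrahydrofuran and C20–O–C7 lactone complete; C11(Br)=C12; C15 and C16 as CH2OTBDPS), via hydroxymethyl alkoxide 21 (not isolated), via spirolactone alkoxide 22 (not isolated)
Conditions: LiN(i-Pr)2 (1.2 equiv), THF, −78 °C; then monomeric CH2O (THF solution, excess), −78 → 0 °C; NH4Cl
Reagents that add atoms: formaldehyde, C=O
Why: Aldol addition of the C10 lithium enolate to formaldehyde anti to the pseudo-axial C5–CH2O arm should set C10 (C20 trans to C6), after which the new alkoxide attacks C7 (acyl shift from the seven- to the six-membered lactone) and the released O6 alkoxide closes the tetrahydrofuran by 5-exo oxa-Michael addition to C3, whose configuration is dictated by the C5 arm.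

Step 16
Reactants: 23 C3–O–C6 ether δ-lactone vinyl bromide
Product: 24 11,12-saturated, bromine-free analogue of 23
Conditions: H2 (1 atm), Pd/C (10 %), Et3N, EtOAc, rt
Reagents that add atoms: none
Why: Hydrogenolysis of the vinyl bromide and hydrogenation of the resulting cis-disubstituted alkene over Pd/C create no stereocentre and leave ketone, lactone and silyl ethers alone.

Step 17
Reactants: 24 bis-TBDPS ether
Product: 25 diol (CH2OH on C8 and on C13)
Conditions: HF·pyridine, THF/pyridine, 0 °C → rt
Reagents that add atoms: none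
Why: Buffered fluoride cleaves both primary silyl ethers under non-basic conditions, which avoids retro-oxa-Michael opening and lactone migration.

Step 18
Reactants: 25 diol
Product: 26 dialdehyde (C15 formyl on C8, C16 formyl on C13, cis)
Conditions: (COCl)2, DMSO, CH2Cl2, −78 °C; then Et3N, −78 → −20 °C
Reagents that add atoms: none
Why: Swern oxidation activates both primary alcohols before base is added, which should prevent lactol and lactone formation from a hydroxy aldehyde.

Step 19
Reactants: 26 dialdehyde
Product: 27 15,16-cis-diol (ring D closed, both hydroxyl groups drawn exo)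
Conditions: SmI2 (2.5 equiv), t-BuOH (2 equiv), THF, −78 °C
Reagents that add atoms: none
Why: SmI2-mediated intramolecular pinacol coupling of a 1,5-dialdehyde should close ring D through the 1,3-diaxial conformer (5-exo ketyl addition) to the cis-diol, whose two carbinol centres are removed in step 20.

Step 20
Reactants: 27 15,16-cis-diol
Product: 28 15,16-dione
Conditions: (COCl)2, DMSO, CH2Cl2, −78 °C; then Et3N
Reagents that add atoms: none
Why: Swern oxidation converts a cis-1,2-diol into the α-diketone without C–C cleavage, and the dione cannot enolize because C8 is quaternary and C13 a bridgehead.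

Step 21
Reactants: 28 15,16-dione
Product: 29 CNP0538153.1 (target)
Conditions: MeMgBr (1.1 equiv), THF, −78 °C; NH4Cl
Reagents that add atoms: methylmagnesium bromide, C[Mg]Br
Why: Grignard addition should occur at the more accessible C16 carbonyl (C15 is shielded by the quaternary C8) and from the exo face of the bicyclo[3.2.1]octane (syn to the one-carbon bridge C14), which puts methyl exo and hydroxyl endo as in the target, the α-diketone being far more electrophilic than the C1 ketone or the lactone.

**Compound list**

1 | 4,4-dimethylcyclohexa-2,5-dien-1-one | CC1(C)C=CC(=O)C=C1 | starting material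
2 | (S)-4,4-dimethyl-5-vinylcyclohex-2-en-1-one | CC1(C)C=CC(=O)C[C@H]1C=C | intermediate
3 | (R)-2,2-dimethyl-5-oxocyclohex-3-ene-1-carbaldehyde | CC1(C)C=CC(=O)C[C@H]1C=O | intermediate
4 | (R)-5-(hydroxymethyl)-4,4-dimethylcyclohex-2-en-1-one | CC1(C)C=CC(=O)C[C@H]1CO | intermediate
5 | norbornadiene (bicyclo[2.2.1]hepta-2,5-diene) | C1=CC2C=CC1C2 | starting material
6 | cis-cyclopent-4-ene-1,3-dicarboxylic acid (meso) | OC(=O)[C@@H]1C[C@@H](C=C1)C(O)=O | intermediate
7 | 3-oxabicyclo[3.2.1]oct-6-ene-2,4-dione (meso anhydride) | O=C1OC(=O)[C@@H]2C[C@H]1C=C2 | intermediate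
8 | (1S,3R)-3-(methoxycarbonyl)cyclopent-4-ene-1-carboxylic acid | COC(=O)[C@@H]1C[C@@H](C=C1)C(O)=O | intermediate
9 | isobutyl carbonic mixed anhydride of 8 | COC(=O)[C@@H]1C[C@@H](C=C1)C(=O)OC(=O)OCC(C)C | intermediate
10 | methyl (1R,4S)-4-(hydroxymethyl)cyclopent-2-ene-1-carboxylate | COC(=O)[C@@H]1C[C@@H](C=C1)CO | intermediate
11 | methyl (1R,4S)-4-[(tert-butyldiphenylsilyloxy)methyl]cyclopent-2-ene-1-carboxylate | COC(=O)[C@@H]1C[C@@H](C=C1)CO[Si](c2ccccc2)(c2ccccc2)C(C)(C)C | intermediate
12 | (1R,4S)-1-(methoxycarbonyl)-4-[(tert-butyldiphenylsilyloxy)methyl]cyclopent-2-ene-1-carboxylic acid (CO2H trans to the C4 side chain) | OC(=O)[C@@]1(C(=O)OC)C[C@@H](C=C1)CO[Si](c2ccccc2)(c2ccccc2)C(C)(C)C | intermediate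
13 | (1S,4S)-1-(hydroxymethyl)-4-[(tert-butyldiphenylsilyloxy)methyl]cyclopent-2-ene-1-carboxylic acid (the two CH2O groups cis) | OC(=O)[C@@]1(CO)C[C@@H](C=C1)CO[Si](c2ccccc2)(c2ccccc2)C(C)(C)C | intermediate
14 | tert-butyldiphenylsilyl ester of 15 | CC(C)(C)[Si](c1ccccc1)(c1ccccc1)OC(=O)[C@@]2(CO[Si](c3ccccc3)(c3ccccc3)C(C)(C)C)C[C@@H](C=C2)CO[Si](c3ccccc3)(c3ccccc3)C(C)(C)C | intermediate
15 | (1S,4S)-1,4-bis[(tert-butyldiphenylsilyloxy)methyl]cyclopent-2-ene-1-carboxylic acid | OC(=O)[C@@]1(CO[Si](c2ccccc2)(c2ccccc2)C(C)(C)C)C[C@@H](C=C1)CO[Si](c2ccccc2)(c2ccccc2)C(C)(C)C | intermediate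
16 | [(1R)-2,2-dimethyl-5-oxocyclohex-3-en-1-yl]methyl (1S,4S)-1,4-bis[(tert-butyldiphenylsilyloxy)methyl]cyclopent-2-ene-1-carboxylate | CC1(C)C=CC(=O)C[C@H]1COC(=O)[C@@]2(CO[Si](c3ccccc3)(c3ccccc3)C(C)(C)C)C[C@@H](C=C2)CO[Si](c3ccccc3)(c3ccccc3)C(C)(C)C | intermediate
17 | [(1R)-2,2-dimethyl-5-oxocyclohex-3-en-1-yl]methyl 6,6-dibromo-2,4-bis[(tert-butyldiphenylsilyloxy)methyl]bicyclo[3.1.0]hexane-2-carboxylate (side chains cis, cyclopropane anti to them) | CC1(C)C=CC(=O)C[C@H]1COC(=O)[C@@]2(CO[Si](c3ccccc3)(c3ccccc3)C(C)(C)C)C[C@@H]([C@@H]3[C@H]2C3(Br)Br)CO[Si](c3ccccc3)(c3ccccc3)C(C)(C)C | intermediate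
18 | [(1R)-5-(tert-butyldimethylsilyloxy)-2,2-dimethylcyclohexa-3,5-dien-1-yl]methyl ester corresponding to 17 (silyl dienol ether) | CC1(C)C=CC(O[Si](C)(C)C(C)(C)C)=C[C@H]1COC(=O)[C@@]2(CO[Si](c3ccccc3)(c3ccccc3)C(C)(C)C)C[C@@H]([C@@H]3[C@H]2C3(Br)Br)CO[Si](c3ccccc3)(c3ccccc3)C(C)(C)C | intermediate
19 | 2-bromocyclohex-2-en-1-ylium triflate from 18 (allyl cation over C9–C11(Br)–C12) | CC1(C)C=CC(O[Si](C)(C)C(C)(C)C)=C[C@H]1COC(=O)[C@@]2(CO[Si](c3ccccc3)(c3ccccc3)C(C)(C)C)C[C@@H](C=C(Br)[CH+]2)CO[Si](c3ccccc3)(c3ccccc3)C(C)(C)C.[O-]S(=O)(=O)C(F)(F)F | intermediate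
20 | seven-membered lactone: ring A enone (H at C10, C9 cis to C6) bonded C10–C9 to ring C with C11(Br)=C12; O6–C7(=O)–C8 oxepanone; CH2OTBDPS on C8 and C13 | CC1(C)C=CC(=O)[C@@H]2[C@H]1COC(=O)[C@@]3(CO[Si](c4ccccc4)(c4ccccc4)C(C)(C)C)C[C@@H](C=C(Br)[C@H]32)CO[Si](c4ccccc4)(c4ccccc4)C(C)(C)C | intermediate
21 | lithium alkoxide of the C10-hydroxymethyl ketone (oxepanone intact) | [Li+].CC1(C)C=CC(=O)[C@]2(C[O-])[C@H]1COC(=O)[C@@]3(CO[Si](c4ccccc4)(c4ccccc4)C(C)(C)C)C[C@@H](C=C(Br)[C@H]32)CO[Si](c4ccccc4)(c4ccccc4)C(C)(C)C | intermediate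
22 | lithium O6-alkoxide of the spiro δ-lactone (C20–O–C7) enone | [Li+].CC1(C)C=CC(=O)[C@]2(COC(=O)[C@@]3(CO[Si](c4ccccc4)(c4ccccc4)C(C)(C)C)C[C@@H](C=C(Br)[C@H]32)CO[Si](c4ccccc4)(c4ccccc4)C(C)(C)C)[C@H]1C[O-] | intermediate
23 | 3,6-ether 7,20-lactone with C11(Br)=C12 and CH2OTBDPS on C8 (C15) and C13 (C16) | CC1(C)[C@@H]2CC(=O)[C@]3(COC(=O)[C@@]4(CO[Si](c5ccccc5)(c5ccccc5)C(C)(C)C)C[C@@H](C=C(Br)[C@H]43)CO[Si](c5ccccc5)(c5ccccc5)C(C)(C)C)[C@H]1CO2 | intermediate
24 | 11,12-saturated, bromine-free analogue of 23 | CC1(C)[C@@H]2CC(=O)[C@]3(COC(=O)[C@@]4(CO[Si](c5ccccc5)(c5ccccc5)C(C)(C)C)C[C@@H](CC[C@H]43)CO[Si](c5ccccc5)(c5ccccc5)C(C)(C)C)[C@H]1CO2 | intermediate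
25 | diol (CH2OH on C8 and C13) | CC1(C)[C@@H]2CC(=O)[C@]3(COC(=O)[C@@]4(CO)C[C@@H](CC[C@H]43)CO)[C@H]1CO2 | intermediate
26 | dialdehyde (CHO on C8 and C13) | CC1(C)[C@@H]2CC(=O)[C@]3(COC(=O)[C@@]4(C=O)C[C@@H](CC[C@H]43)C=O)[C@H]1CO2 | intermediate
27 | 15,16-cis-diol (ring D closed, both OH exo) | CC1(C)[C@@H]2CC(=O)[C@]3(COC(=O)[C@@]45C[C@@H](CC[C@H]43)[C@H](O)[C@@H]5O)[C@H]1CO2 | intermediate
28 | 15,16-dione | CC1(C)[C@@H]2CC(=O)[C@]3(COC(=O)[C@@]45C[C@@H](CC[C@H]43)C(=O)C5=O)[C@H]1CO2 | intermediate
29 | CNP0538153.1 | CC1(C)[C@@H]2CC(=O)[C@]3(COC(=O)[C@@]45C[C@@H](CC[C@H]43)[C@@](C)(O)C5=O)[C@H]1CO2 | target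

**Step count and risks**

Total step count: 21 (ring A fragment, steps 1–2; cyclopentene fragment, steps 3–10; union and endgame, steps 11–21). Longest linear sequence: 19 steps (from 5 through steps 3–21).

Steps most likely to fail:

1. Step 14 (the proposed new method). The allyl cation may be captured by a silyl ether oxygen, lose a proton to a bromodiene, or the dienol ether may be protodesilylated before the seven-membered ring closes. Fallback with known chemistry, replacing the cationic closure by an anionic one: it sets out from 17, before silylation. Heating 17 in toluene at 110 °C should effect the well-known thermal electrocyclic ring expansion to the 2,3-dibromocyclohex-2-enyl ester F1. KN(SiMe3)2 in THF at −78 °C then forms the α′-enolate of the enone, which displaces the allylic bromide by intramolecular SN2′ alkylation at C9. The sequence comes back to the route at 20.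

2. Step 15. Retro-aldol loss of formaldehyde may outrun the acyl shift, or the acyl shift may stop short of the six-membered lactone. Fallback separating the three events: it sets out from 20. The lithium enolate is alkylated irreversibly with 4-methoxybenzyl chloromethyl ether to give the C10-(4-methoxybenzyloxymethyl) ketone F2. DDQ in wet CH2Cl2 frees the hydroxymethyl ketone F3. DBU in toluene then drives the seven-to-six translactonization and the oxa-Michael closure. The sequence comes back to the route at 23.

3. Step 21. The Grignard reagent may attack the wrong carbonyl of the dione (C15) or add twice. Fallback that differentiates C15 and C16 before methyl addition: it sets out from 26. A triazolium-derived N-heterocyclic carbene (triazolium salt, DBU, THF) catalyses an intramolecular benzoin reaction in which the acyl anion equivalent forms at the less hindered C16 aldehyde, giving the 15-hydroxy-16-ketone F4. MeMgBr with CeCl3 (exo attack on the only ring D ketone) gives the 16-methyl-15,16-diol F5. Parikh–Doering oxidation of its secondary alcohol comes back to the route at 29, the target.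

Further compounds
F1 | step 14 | [(1R)-2,2-dimethyl-5-oxocyclohex-3-en-1-yl]methyl 2,3-dibromo-1,5-bis[(tert-butyldiphenylsilyloxy)methyl]cyclohex-2-ene-1-carboxylate type allylic dibromide (C9=C11(Br), Br on C12) | CC1(C)C=CC(=O)C[C@H]1COC(=O)[C@@]2(CO[Si](c3ccccc3)(c3ccccc3)C(C)(C)C)C[C@@H]([C@@H](Br)C(Br)=C2)CO[Si](c3ccccc3)(c3ccccc3)C(C)(C)C
F2 | step 15 | C10-(4-methoxybenzyloxymethyl) derivative of 20 | CC1(C)C=CC(=O)[C@]2(COCc3ccc(OC)cc3)[C@H]1COC(=O)[C@@]3(CO[Si](c4ccccc4)(c4ccccc4)C(C)(C)C)C[C@@H](C=C(Br)[C@H]32)CO[Si](c4ccccc4)(c4ccccc4)C(C)(C)C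
F3 | step 15 | C10-hydroxymethyl ketone (neutral form of 21) | CC1(C)C=CC(=O)[C@]2(CO)[C@H]1COC(=O)[C@@]3(CO[Si](c4ccccc4)(c4ccccc4)C(C)(C)C)C[C@@H](C=C(Br)[C@H]32)CO[Si](c4ccccc4)(c4ccccc4)C(C)(C)C
F4 | step 21 | 15-hydroxy-16-ketone (ring D acyloin, OH exo) | CC1(C)[C@@H]2CC(=O)[C@]3(COC(=O)[C@@]45C[C@@H](CC[C@H]43)C(=O)[C@@H]5O)[C@H]1CO2
F5 | step 21 | 16-methyl-15,16-diol (16-OH endo, 15-OH exo) | CC1(C)[C@@H]2CC(=O)[C@]3(COC(=O)[C@@]45C[C@@H](CC[C@H]43)[C@@](C)(O)[C@@H]5O)[C@H]1CO2
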